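The cycloheptane is disconnected at C4–C5 and C7–C8, leaving a 1-vinyl-2-methylcyclopentene that (−)-α-bisabolol supplies by oxidative cleavage and ring contraction. In one operation a rhodium vinylcarbenoid exploits the C4=C10–C9=C8 diene: it cyclopropanates the terminal C8=C9 alkene and the cis-divinylcyclopropane rearranges, closing the seven-membered ring C4–C10 and creating quaternary C4 by joining C5 to the fully substituted alkene carbon of the five-membered ring; the C6=C7 enoate and C9=C10 alkene left behind serve the acetoxy/methylidene unit and the ring-fusion hydrogen. The precursor carries C11–C14 as a γ-lactone, not a lactol acetal: one stereoisomer, no hydridic acetal C–H, and no contest between two aldehydes for the C11 hydroxyl.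

Key step: step 6

Remark (numbering): atom labels in the text follow the target: C1 ring CH bearing the side chain, C2, C3, C4 quaternary methyl carbon, C5, C6 ring acetoxy carbon, C7 methylidene-bearing carbon, C8, C9, C10 ring-fusion CH, C11 carbinol carbon, C12, C13, C14 side-chain acetoxy carbon, C15 isopropenyl carbon; compound names use systematic locants.

Remark (assumption): Rh2(S-DOSP)4 is taken as the catalyst enantiomer that gives the 1S,2S cyclopropane, by analogy with the established facial preference of this catalyst family toward monosubstituted alkenes; the lactone is a spectator-group choice that leaves the skeleton and the bonds formed in the key step unchanged.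

Step 1
Reactants: 1 (−)-α-bisabolol
Product: 3 (5S)-5-methyl-5-[(1S)-4-methylcyclohex-3-en-1-yl]oxolan-2-one, via oxolanyl carbinol 2 (not isolated)
Conditions: pyridinium chlorochromate (C5H5NH[CrO3Cl], 5 equiv), Celite, CH2Cl2, rt → 40 °C
Reagents that add atoms: pyridinium chlorochromate, [O-][Cr](=O)(=O)Cl.c1cc[nH+]cc1
Why: Hexavalent-chromium oxidative cyclization–cleavage of a bishomoallylic tertiary alcohol: the chromate ester of the C11 hydroxyl adds across the flexible side-chain alkene (the ring alkene could be reached only through a strained bridged transition state), and the β-hydroxy ether formed fragments with loss of acetone and is oxidised on to the γ-lactone, leaving both stereocentres untouched.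

Step 2
Reactants: 3 (5S)-5-methyl-5-[(1S)-4-methylcyclohex-3-en-1-yl]oxolan-2-one
Product: 5 (3S)-3-[(2S)-2-methyl-5-oxooxolan-2-yl]-6-oxoheptanal, via ozonide 4 (not isolated)
Conditions: O3, CH2Cl2, −78 °C; then PPh3, −78 °C → rt
Reagents that add atoms: ozone, [O-][O+]=O
Why: Ozonolysis of the one remaining alkene with reductive work-up should give the 1,6-keto aldehyde, the lactone being inert and neither stereocentre lying α to a carbonyl group.

Step 3
Reactants: 5 (3S)-3-[(2S)-2-methyl-5-oxooxolan-2-yl]-6-oxoheptanal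
Product: 6 (5S)-2-methyl-5-[(2S)-2-methyl-5-oxooxolan-2-yl]cyclopent-1-ene-1-carbaldehyde
Conditions: piperidine (0.3 equiv), AcOH (0.3 equiv), toluene, 70 °C
Reagents that add atoms: none
Why: Amine-catalysed intramolecular aldol condensation, in which the enamine of the aldehyde attacks the methyl ketone (5-enolexo) and dehydration gives the tetrasubstituted enal; C1 is attached to the α-carbon but is not itself enolisable, so it is not epimerised.

Step 4
Reactants: 6 (5S)-2-methyl-5-[(2S)-2-methyl-5-oxooxolan-2-yl]cyclopent-1-ene-1-carbaldehyde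
Product: 7 (5S)-5-[(1S)-2-ethenyl-3-methylcyclopent-2-en-1-yl]-5-methyloxolan-2-one
Conditions: Ph3PCH3Br (1.3 equiv), KOtBu (1.2 equiv), THF, 0 °C, 1 h
Reagents that add atoms: methyltriphenylphosphonium bromide, C[P+](c1ccccc1)(c1ccccc1)c1ccccc1.[Br-]
Why: Wittig methylenation of the aldehyde by the non-stabilised ylide is far faster at 0 °C than attack on the lactone and should give the 1-vinyl-2-methylcyclopentene.

Step 5
Reactants: 8 methyl but-3-enoate
Product: 9 methyl 2-diazobut-3-enoate
Conditions: 4-acetamidobenzenesulfonyl azide (1.2 equiv), 1,8-diazabicyclo[5.4.0]undec-7-ene (1.2 equiv), MeCN, 0 °C, 30 min; extracted into hexanes and used cold at once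
Reagents that add atoms: 4-acetamidobenzenesulfonyl azide, CC(=O)Nc1ccc(cc1)S(=O)(=O)N=[N+]=[N-]
Why: Regitz diazo transfer to the methylene that is both allylic and α to the ester gives the vinyldiazoacetate, which is kept cold and used immediately because it cyclises to a pyrazole on standing.

Step 6
Reactants: 7 (5S)-5-[(1S)-2-ethenyl-3-methylcyclopent-2-en-1-yl]-5-methyloxolan-2-one, 9 methyl 2-diazobut-3-enoate
Product: 11 methyl (1S,3aR)-3a-methyl-1-[(2S)-2-methyl-5-oxooxolan-2-yl]-1,2,3,3a,4,7-hexahydroazulene-6-carboxylate, via cis-divinylcyclopropane 10 (not isolated)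
Conditions: Rh2(S-DOSP)4 (dirhodium tetrakis[(S)-N-(4-dodecylbenzenesulfonyl)prolinate], 2 mol %), hexanes/toluene 4:1, −40 °C → rt, 9 (3 equiv) added over 2 h; then 60 °C, 2 h
Reagents that add atoms: none
Why: The divalent-rhodium catalyst converts 9 into an electrophilic vinylcarbenoid that adds to the terminal C8=C9 alkene of 7 (the tetrasubstituted C4=C10 alkene is too hindered), placing the carbenoid vinyl group cis to the cyclopentenyl group, and the resulting cis-divinylcyclopropane 10 undergoes a boat-shaped [3,3] shift that forms C4–C5 and breaks C7–C9. The closest known reaction type is the tandem cyclopropanation/Cope rearrangement of vinyldiazoacetates with 1-vinylcycloalkenes, a formal (4+3) cycloaddition. The seven-membered ring closes by strain-driven ring expansion of the cyclopropane, the bond to quaternary C4 being made inside the six-atom pericyclic array and not by an external reagent approaching a hindered carbon. The one new stereocentre that survives, C4, is set by chirality transfer from C9 of the cyclopropane, and C9 is fixed by the chiral prolinate ligands, the S catalyst being the enantiomer expected on the usual facial model to give the 1S,2S cyclopropane. The selectivity required is bonding of C5 to the face of C4 opposite the C1 substituent: in the boat of the 1S,2S cyclopropane the lactone-bearing C11 points away from the incoming C5=C6 unit, whereas the other cyclopropane would force the two together, so catalyst control and the steric demand of the substrate work in the same direction. Cyclopropanation is secured over C–H insertion by the electron-rich, unhindered terminal alkene and by a precursor that offers no C–H bond flanked by two oxygens.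

Step 7
Reactants: 11 methyl (1S,3aR)-3a-methyl-1-[(2S)-2-methyl-5-oxooxolan-2-yl]-1,2,3,3a,4,7-hexahydroazulene-6-carboxylate
Product: 13 (1S,3aR)-3a-methyl-1-[(2S)-2-methyl-5-oxooxolan-2-yl]-1,2,3,3a,4,7-hexahydroazulene-6-carboxylic acid, via dilithium hydroxy dicarboxylate 12 (not isolated)
Conditions: LiOH·H2O (5 equiv), THF/MeOH/H2O, rt; then 1 M HCl to pH 2, rt, 1 h
Reagents that add atoms: lithium hydroxide, [Li+].[OH-]
Why: Saponification cleaves the methyl ester (and opens the lactone), and on acidification the tertiary γ-hydroxy acid should reclose to the γ-lactone, leaving the conjugated carboxylic acid as the only free acid; the doubly allylic C8 methylene is not vinylogous to the ester, so the skipped diene should not migrate.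

Step 8
Reactants: 13 (1S,3aR)-3a-methyl-1-[(2S)-2-methyl-5-oxooxolan-2-yl]-1,2,3,3a,4,7-hexahydroazulene-6-carboxylic acid
Product: 15 (5S)-5-[(1S,3aR)-6-(hydroxymethyl)-3a-methyl-1,2,3,3a,4,7-hexahydroazulen-1-yl]-5-methyloxolan-2-one, via mixed carbonic anhydride 14 (not isolated)
Conditions: i-BuOCOCl (1.1 equiv), N-methylmorpholine (1.1 equiv), THF, −15 °C; then NaBH4 (3 equiv), THF/H2O, 0 °C
Reagents that add atoms: none
Why: Activation of the acid as a mixed carbonic anhydride followed by borohydride reduction gives the primary allylic alcohol, and is chosen over an aluminium hydride because NaBH4 at 0 °C does not reduce the γ-lactone.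

Step 9
Reactants: 15 (5S)-5-[(1S,3aR)-6-(hydroxymethyl)-3a-methyl-1,2,3,3a,4,7-hexahydroazulen-1-yl]-5-methyloxolan-2-one
Product: 16 (5S)-5-[(1S,3aR,5S,6S)-5,6-epoxy-6-(hydroxymethyl)-3a-methyl-1,2,3,3a,4,5,6,7-octahydroazulen-1-yl]-5-methyloxolan-2-one
Conditions: Ti(OiPr)4 (10 mol %), L-(+)-diethyl tartrate (12 mol %), t-BuOOH (2 equiv), 4 Å molecular sieves, CH2Cl2, −20 °C
Reagents that add atoms: tert-butyl hydroperoxide, CC(C)(C)OO
Why: Sharpless asymmetric epoxidation acts only on the allylic alcohol (C6=C7) and not on the isolated C9=C10 alkene, and the L-tartrate complex delivers oxygen to the face that makes C6 and C7 both S, which is also the face away from the C4 methyl group, so reagent and substrate control agree.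

Step 10
Reactants: 16 (5S)-5-[(1S,3aR,5S,6S)-5,6-epoxy-6-(hydroxymethyl)-3a-methyl-1,2,3,3a,4,5,6,7-octahydroazulen-1-yl]-5-methyloxolan-2-one
Product: 17 (5S)-5-[(1S,3aR,5S,6S,8aS)-5,6-epoxy-6-(hydroxymethyl)-3a-methyldecahydroazulen-1-yl]-5-methyloxolan-2-one
Conditions: H2 (3 atm), PtO2 (10 mol %), EtOAc, rt
Reagents that add atoms: none
Why: Heterogeneous catalytic hydrogenation of the trisubstituted C9=C10 alkene should add hydrogen syn from the face opposite the C4 methyl group and the bulky C1 substituent, which lie on the same side, so that C10–H is set trans to the angular methyl (8aS); the trialkyl epoxide should survive platinum in a neutral solvent.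

Step 11
Reactants: 17 (5S)-5-[(1S,3aR,5S,6S,8aS)-5,6-epoxy-6-(hydroxymethyl)-3a-methyldecahydroazulen-1-yl]-5-methyloxolan-2-one
Product: 18 (5S)-5-[(1S,3aR,5S,6R,8aS)-5,6-epoxy-6-(iodomethyl)-3a-methyldecahydroazulen-1-yl]-5-methyloxolan-2-one
Conditions: I2 (1.5 equiv), PPh3 (1.5 equiv), imidazole (3 equiv), CH2Cl2, 0 °C → rt
Reagents that add atoms: iodine, [I][I]
Why: Appel-type iodination of the primary alcohol through its alkoxyphosphonium salt runs under imidazole-buffered conditions that leave the epoxide and lactone intact (the 6R descriptor reflects only the changed substituent priority).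

Step 12
Reactants: 18 (5S)-5-[(1S,3aR,5S,6R,8aS)-5,6-epoxy-6-(iodomethyl)-3a-methyldecahydroazulen-1-yl]-5-methyloxolan-2-one
Product: 19 (5S)-5-[(1S,3aR,5S,8aS)-5-hydroxy-3a-methyl-6-methylidenedecahydroazulen-1-yl]-5-methyloxolan-2-one
Conditions: Zn dust (10 equiv), NH4Cl (3 equiv), EtOH/H2O 9:1, 60 °C
Reagents that add atoms: none
Why: Zinc-mediated reductive elimination of the β-iodo epoxide (insertion into C–I, then β-elimination that opens the oxirane) gives the transposed allylic alcohol, the C6–O bond made in the epoxidation being retained so that C6 stays S while C7 becomes the exocyclic methylidene carbon.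

Step 13
Reactants: 19 (5S)-5-[(1S,3aR,5S,8aS)-5-hydroxy-3a-methyl-6-methylidenedecahydroazulen-1-yl]-5-methyloxolan-2-one, 20 2-bromopropene
Product: 23 (6S)-6-hydroxy-6-[(1S,3aR,5S,8aS)-5-hydroxy-3a-methyl-6-methylidenedecahydroazulen-1-yl]-2-methylhept-1-en-3-one, via isopropenyllithium 21 (not isolated), via dilithium hemiketal alkoxide 22 (not isolated)
Conditions: 20 (3.5 equiv), t-BuLi (7 equiv), Et2O, −78 °C; then 19 in THF, −78 °C, 1 h; sat. aq. NH4Cl at −78 °C
Reagents that add atoms: none
Why: Addition of an alkenyllithium to a γ-lactone should stop at the ketone oxidation level because the cyclic lithium hemiketal is stable at −78 °C and gives the enone only on quenching, one equivalent of the reagent being spent on the C6 hydroxyl.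

Step 14
Reactants: 23 (6S)-6-hydroxy-6-[(1S,3aR,5S,8aS)-5-hydroxy-3a-methyl-6-methylidenedecahydroazulen-1-yl]-2-methylhept-1-en-3-one
Product: 24 (3S,6S)-6-[(1S,3aR,5S,8aS)-5-hydroxy-3a-methyl-6-methylidenedecahydroazulen-1-yl]-2-methylhept-1-ene-3,6-diol
Conditions: (R)-2-methyl-CBS-oxazaborolidine [(R)-1-methyl-3,3-diphenyltetrahydro-1H,3H-pyrrolo[1,2-c][1,3,2]oxazaborole, 1.0 equiv], catecholborane (C6H4O2BH, 3 equiv), toluene, −78 °C; then MeOH, 1 M NaOH
Reagents that add atoms: none
Why: Corey–Bakshi–Shibata reduction, in which the ketone binds the catalyst boron anti to the larger isopropenyl group so that the R catalyst should give the S carbinol at C14 (C3 of the heptene chain), catecholborane being chosen because it does not hydroborate the two 1,1-disubstituted alkenes at −78 °C.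

Step 15
Reactants: 24 (3S,6S)-6-[(1S,3aR,5S,8aS)-5-hydroxy-3a-methyl-6-methylidenedecahydroazulen-1-yl]-2-methylhept-1-ene-3,6-diol
Product: 25 (1S,3aR,5S,8aS)-1-[(2S,5S)-5-acetoxy-2-hydroxy-6-methylhept-6-en-2-yl]-3a-methyl-6-methylidenedecahydroazulen-5-yl acetate (target CNP0151143.1)
Conditions: Ac2O (4 equiv), pyridine, 4-(dimethylamino)pyridine (5 mol %), CH2Cl2, 0 °C → rt
Reagents that add atoms: acetic anhydride, CC(=O)OC(C)=O
Why: Nucleophile-catalysed acylation of the two secondary allylic alcohols (C6 and C14) is fast, whereas the hindered tertiary C11 hydroxyl should not react at this temperature, so the diacetate forms with every stereocentre unchanged.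

Compound list

1 | (−)-α-bisabolol, (2S)-6-methyl-2-[(1S)-4-methylcyclohex-3-en-1-yl]hept-5-en-2-ol | CC1=CC[C@H](CC1)[C@](C)(CCC=C(C)C)O | starting material
2 | 2-{(5S)-5-methyl-5-[(1S)-4-methylcyclohex-3-en-1-yl]oxolan-2-yl}propan-2-ol (oxolane C2 epimers, held as chromate ester) | CC1=CC[C@H](CC1)[C@]2(C)CCC(O2)C(C)(C)O | intermediate (not isolated)
3 | (5S)-5-methyl-5-[(1S)-4-methylcyclohex-3-en-1-yl]oxolan-2-one | CC1=CC[C@H](CC1)[C@]2(C)CCC(=O)O2 | intermediate
4 | secondary ozonide of 3, (5S)-5-methyl-5-[(4S)-1-methyl-7,8,9-trioxabicyclo[4.2.1]nonan-4-yl]oxolan-2-one (bridgeheads undefined) | CC12CC[C@H]([C@]3(C)CCC(=O)O3)CC(OO1)O2 | intermediate (not isolated)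
5 | (3S)-3-[(2S)-2-methyl-5-oxooxolan-2-yl]-6-oxoheptanal | O=CC[C@H](CCC(C)=O)[C@]1(C)CCC(=O)O1 | intermediate
6 | (5S)-2-methyl-5-[(2S)-2-methyl-5-oxooxolan-2-yl]cyclopent-1-ene-1-carbaldehyde | O=CC1=C(C)CC[C@@H]1[C@]2(C)CCC(=O)O2 | intermediate
7 | (5S)-5-[(1S)-2-ethenyl-3-methylcyclopent-2-en-1-yl]-5-methyloxolan-2-one | C=CC1=C(C)CC[C@@H]1[C@]2(C)CCC(=O)O2 | intermediate (key-step precursor)
8 | methyl but-3-enoate | C=CCC(=O)OC | starting material
9 | methyl 2-diazobut-3-enoate | C=CC(=[N+]=[N-])C(=O)OC | intermediate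
10 | methyl (1S,2S)-1-ethenyl-2-{(5S)-2-methyl-5-[(2S)-2-methyl-5-oxooxolan-2-yl]cyclopent-1-en-1-yl}cyclopropane-1-carboxylate | C=C[C@@]1(C(=O)OC)C[C@H]1C2=C(C)CC[C@@H]2[C@]3(C)CCC(=O)O3 | intermediate (not isolated)
11 | methyl (1S,3aR)-3a-methyl-1-[(2S)-2-methyl-5-oxooxolan-2-yl]-1,2,3,3a,4,7-hexahydroazulene-6-carboxylate | O=C1CC[C@](C)(O1)[C@H]2CC[C@]3(C)CC=C(C(=O)OC)CC=C23 | intermediate (key-step product)
12 | dilithium (1S,3aR)-1-[(2S)-4-carboxylato-2-hydroxybutan-2-yl]-3a-methyl-1,2,3,3a,4,7-hexahydroazulene-6-carboxylate | [Li+].[Li+].[O-]C(=O)CC[C@](C)(O)[C@H]1CC[C@]2(C)CC=C(C(=O)[O-])CC=C12 | intermediate (not isolated)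
13 | (1S,3aR)-3a-methyl-1-[(2S)-2-methyl-5-oxooxolan-2-yl]-1,2,3,3a,4,7-hexahydroazulene-6-carboxylic acid | O=C1CC[C@](C)(O1)[C@H]2CC[C@]3(C)CC=C(C(=O)O)CC=C23 | intermediate
14 | (1S,3aR)-3a-methyl-1-[(2S)-2-methyl-5-oxooxolan-2-yl]-1,2,3,3a,4,7-hexahydroazulene-6-carboxylic 2-methylpropyl carbonic anhydride | O=C1CC[C@](C)(O1)[C@H]2CC[C@]3(C)CC=C(C(=O)OC(=O)OCC(C)C)CC=C23 | intermediate (not isolated)
15 | (5S)-5-[(1S,3aR)-6-(hydroxymethyl)-3a-methyl-1,2,3,3a,4,7-hexahydroazulen-1-yl]-5-methyloxolan-2-one | O=C1CC[C@](C)(O1)[C@H]2CC[C@]3(C)CC=C(CO)CC=C23 | intermediate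
16 | (5S)-5-[(1S,3aR,5S,6S)-5,6-epoxy-6-(hydroxymethyl)-3a-methyl-1,2,3,3a,4,5,6,7-octahydroazulen-1-yl]-5-methyloxolan-2-one | O=C1CC[C@](C)(O1)[C@H]2CC[C@]3(C)C[C@@H]4O[C@]4(CO)CC=C23 | intermediate
17 | (5S)-5-[(1S,3aR,5S,6S,8aS)-5,6-epoxy-6-(hydroxymethyl)-3a-methyldecahydroazulen-1-yl]-5-methyloxolan-2-one | O=C1CC[C@](C)(O1)[C@H]2CC[C@]3(C)C[C@@H]4O[C@]4(CO)CC[C@@H]23 | intermediate
18 | (5S)-5-[(1S,3aR,5S,6R,8aS)-5,6-epoxy-6-(iodomethyl)-3a-methyldecahydroazulen-1-yl]-5-methyloxolan-2-one | O=C1CC[C@](C)(O1)[C@H]2CC[C@]3(C)C[C@@H]4O[C@]4(CI)CC[C@@H]23 | intermediate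
19 | (5S)-5-[(1S,3aR,5S,8aS)-5-hydroxy-3a-methyl-6-methylidenedecahydroazulen-1-yl]-5-methyloxolan-2-one | O=C1CC[C@](C)(O1)[C@H]2CC[C@]3(C)C[C@H](O)C(=C)CC[C@@H]23 | intermediate
20 | 2-bromopropene | CC(Br)=C | starting material
21 | isopropenyllithium (prop-1-en-2-yllithium) | [Li]C(C)=C | intermediate (not isolated)
22 | dilithium (2S)-2-methyl-2-[(1S,3aR,5S,8aS)-3a-methyl-6-methylidene-5-oxidodecahydroazulen-1-yl]-5-(prop-1-en-2-yl)oxolan-5-olate (oxolane C5 undefined) | [Li+].[Li+].C=C(C)C1([O-])CC[C@](C)(O1)[C@H]2CC[C@]3(C)C[C@H]([O-])C(=C)CC[C@@H]23 | intermediate (not isolated)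
23 | (6S)-6-hydroxy-6-[(1S,3aR,5S,8aS)-5-hydroxy-3a-methyl-6-methylidenedecahydroazulen-1-yl]-2-methylhept-1-en-3-one | C=C(C)C(=O)CC[C@](C)(O)[C@H]1CC[C@]2(C)C[C@H](O)C(=C)CC[C@@H]12 | intermediate
24 | (3S,6S)-6-[(1S,3aR,5S,8aS)-5-hydroxy-3a-methyl-6-methylidenedecahydroazulen-1-yl]-2-methylhept-1-ene-3,6-diol | C=C(C)[C@H](CC[C@](C)(O)[C@H]1CC[C@]2(C)C[C@H](O)C(=C)CC[C@@H]12)O | intermediate
25 | (1S,3aR,5S,8aS)-1-[(2S,5S)-5-acetoxy-2-hydroxy-6-methylhept-6-en-2-yl]-3a-methyl-6-methylidenedecahydroazulen-5-yl acetate | C=C(C)[C@H](CC[C@](C)(O)[C@H]1CC[C@]2(C)C[C@H](OC(C)=O)C(=C)CC[C@@H]12)OC(C)=O | target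

Total step count: 15. Longest linear sequence: 14 steps from 1 (steps 1–4 and 6–15); step 5 is a one-step branch.

Steps most likely to fail

Step 6. The cyclopropanation may show poor facial control if the conformational bias of the diene overrules the catalyst, or the carbenoid may be lost by dimerisation before it meets the hindered diene. The fallback moves stereocontrol from the catalyst to a covalently bound auxiliary. It sets out from 7: but-3-enoic acid is esterified with (S)-pantolactone (N,N'-dicyclohexylcarbodiimide, 4-(dimethylamino)pyridine) to give (3S)-4,4-dimethyl-2-oxooxolan-3-yl but-3-enoate F1, and diazo transfer as in step 5 gives (3S)-4,4-dimethyl-2-oxooxolan-3-yl 2-diazobut-3-enoate F2. Decomposition of this with achiral Rh2(O2CC7H15)4 (dirhodium tetraoctanoate) in the presence of 7 should give, through the auxiliary-bearing cis-divinylcyclopropane F3, the pantolactonyl ester of the cycloheptadiene acid F4. Saponification under the conditions of step 7 removes the auxiliary and the route is rejoined at 13 (through 12). The S auxiliary is proposed; its enantiomer would be used if a trial showed the opposite sense.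

Step 10. Hydrogen may be delivered to the wrong face of C10 (cis ring fusion), or the alkene may migrate on the metal surface to the tetrasubstituted C1=C10 position, which would also erase C1. The fallback replaces surface hydrogenation by radical hydrogen-atom-transfer hydrogenation. It sets out from 16: Mn(dpm)3 (tris(2,2,6,6-tetramethylheptane-3,5-dionato)manganese, trivalent manganese, 10 mol %), PhSiH3, t-BuOOH, i-PrOH, rt. A hydrogen atom adds to C9 and the tertiary C10 radical should be quenched from the face opposite the methyl group and the C1 substituent, with no metal-surface isomerisation; the route is rejoined at 17. It makes no compound outside the main list (entry F0).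

Step 13. The alkenyllithium may add a second time, or in conjugate fashion, if the hemiketal alkoxide collapses to the enone before the quench. The fallback changes the acyl donor to one that gives a chelated, non-collapsing adduct. It sets out from 19: the lactone is opened with MeNH(OMe)·HCl and i-PrMgCl (THF, −20 °C) to (4S)-4-hydroxy-4-[(1S,3aR,5S,8aS)-5-hydroxy-3a-methyl-6-methylidenedecahydroazulen-1-yl]-N-methoxy-N-methylpentanamide F5. Isopropenylmagnesium bromide F6, made from 20 and Mg in THF, is then added in excess to cover the two hydroxyls; the magnesium chelate holds until work-up, and the route is rejoined at 23.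

Further compounds

F1 | step 6 | (3S)-4,4-dimethyl-2-oxooxolan-3-yl but-3-enoate | C=CCC(=O)O[C@@H]1C(=O)OCC1(C)C
F2 | step 6 | (3S)-4,4-dimethyl-2-oxooxolan-3-yl 2-diazobut-3-enoate | C=CC(=[N+]=[N-])C(=O)O[C@@H]1C(=O)OCC1(C)C
F3 | step 6 | (3S)-4,4-dimethyl-2-oxooxolan-3-yl (1S,2S)-1-ethenyl-2-{(5S)-2-methyl-5-[(2S)-2-methyl-5-oxooxolan-2-yl]cyclopent-1-en-1-yl}cyclopropane-1-carboxylate | C=C[C@@]1(C(=O)O[C@@H]2C(=O)OCC2(C)C)C[C@H]1C3=C(C)CC[C@@H]3[C@]4(C)CCC(=O)O4
F4 | step 6 | (3S)-4,4-dimethyl-2-oxooxolan-3-yl (1S,3aR)-3a-methyl-1-[(2S)-2-methyl-5-oxooxolan-2-yl]-1,2,3,3a,4,7-hexahydroazulene-6-carboxylate | O=C1CC[C@](C)(O1)[C@H]2CC[C@]3(C)CC=C(C(=O)O[C@@H]4C(=O)OCC4(C)C)CC=C23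
F0 | step 10 | none | none
F5 | step 13 | (4S)-4-hydroxy-4-[(1S,3aR,5S,8aS)-5-hydroxy-3a-methyl-6-methylidenedecahydroazulen-1-yl]-N-methoxy-N-methylpentanamide | CON(C)C(=O)CC[C@](C)(O)[C@H]1CC[C@]2(C)C[C@H](O)C(=C)CC[C@@H]12
F6 | step 13 | isopropenylmagnesium bromide | C=C(C)[Mg]Br
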